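Numbering: decalin C1–C10 (C4 = methylene carbon; C5 = CH and C10 = C(Me) ring fusion; C8 = CH(Me); C9 = C(Me)(C11H2Ar)); β is the face of the C10 methyl. The strategy rests on ring B: its vicinal quaternary bond C9–C10 and its C7–C8 bond are the two bonds a tiglate (C8=C9, C11 carbonyl) forms with the diene C10=C5–C6=C7 of a 3-methyl-2-vinylcyclohexene, and C11 on C9 and the oxygenated C4 of ring A lie on the same α face, so a C4–O–C11 ester can hold the partners.
Target ⇒ trans-decalin 4α,11-diol: C11 is arylated as its aldehyde with a magnesiated methyl 4-hydroxybenzoate and then deoxygenated; C4 is methylenated from the ketone.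
Diol ⇒ Δ5-diol (C5–H by hydroxyl-directed hydrogenation) ⇒ bridged δ-lactone (LiAlH4).
Lactone ⇒ (R)-3-methyl-2-vinylcyclohex-2-enyl tiglate by an ester-tethered type 2 intramolecular Diels–Alder: ring A is bought, ring B and the lactone bridge close together, and C8, C9, C10 are set.
Tiglate ⇒ 3-methylcyclohex-2-enone (α-iodination, CBS reduction, Suzuki vinylation, esterification with tiglic acid).

Key step: step 5

Remark: the (S)-CBS catalyst is taken to follow its usual model (iodoalkenyl carbon as the large group) and so to give the (R)-carbinol; the C11 carbinol centre of 18 and 19 is an inconsequential epimer mixture.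

Step 1
Reactants: 1 3-methylcyclohex-2-en-1-one
Product: 2 2-iodo-3-methylcyclohex-2-en-1-one
Conditions: I2, pyridine, DMAP (cat.), CH2Cl2, rt
Reagents that add atoms: iodine, II
Why: α-Iodination of the enone by conjugate addition of the amine, iodination of the enolate and elimination (Baylis–Hillman-type α-halogenation) should place iodine on C2 only.

Step 2
Reactants: 2 2-iodo-3-methylcyclohex-2-en-1-one
Product: 3 (R)-2-iodo-3-methylcyclohex-2-en-1-ol
Conditions: (S)-Me-CBS (10 mol%), BH3·SMe2, THF, −20 °C; then H2O
Reagents that add atoms: none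
Why: Corey–Bakshi–Shibata reduction, in which the catalyst binds the carbonyl anti to the bulky iodoalkenyl side and delivers hydride to one face, should set the carbinol carbon (the future C4) as R.

Step 3
Reactants: 3 (R)-2-iodo-3-methylcyclohex-2-en-1-ol; 4 vinylboronic acid pinacol ester
Product: 5 (R)-3-methyl-2-vinylcyclohex-2-en-1-ol
Conditions: Pd(OAc)2 (5 mol%), SPhos (10 mol%), K3PO4, THF/H2O, 60 °C
Reagents that add atoms: none
Why: Suzuki–Miyaura coupling of the alkenyl iodide with the vinylboronate, with a biaryl dialkylphosphine for the doubly flanked C–I bond, tolerates the free carbinol and does not touch its configuration.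

Step 4
Reactants: 5 (R)-3-methyl-2-vinylcyclohex-2-en-1-ol; 6 tiglic acid [(E)-2-methylbut-2-enoic acid]
Product: 7 (1R)-3-methyl-2-vinylcyclohex-2-en-1-yl (2E)-2-methylbut-2-enoate
Conditions: DCC, DMAP, CH2Cl2, 0 °C → rt
Reagents that add atoms: none
Why: Steglich esterification acylates oxygen without breaking the C4–O bond, so the (R) centre and the (E) geometry of the tiglate are kept.

Step 5
Reactants: 7 (1R)-3-methyl-2-vinylcyclohex-2-en-1-yl (2E)-2-methylbut-2-enoate
Product: 8 bridged δ-lactone: 4α-hydroxy-8β,9β,10β-trimethyl-Δ5(6)-octalin-9α-carboxylic acid 11→4 lactone (C5=C6 at the bridgehead)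
Conditions: CH2Cl2 (0.02 M), BHT (cat.), 1.5 GPa (15 kbar), 60 °C
Reagents that add atoms: none
Why: Proposed new method: heat and pressure should drive a concerted, asynchronous thermal [4+2] in which the ester C4–O–C11(=O) ties the dienophile carbon C9 to the internal diene carbon C5, so that C8 first engages the unsubstituted vinyl terminus C7 and C9 then closes onto the fully substituted C10; the closest known chemistry is the type 2 intramolecular Diels–Alder reaction, which gives bicyclo[3.3.1]non-1-enes from three-atom all-carbon tethers only at very high temperature and larger bridged rings under Lewis acid catalysis, together with the high-pressure Diels–Alder reaction used to forge adjacent quaternary carbons. Ring B (C5–C6–C7–C8–C9–C10) closes as the new cyclohexene, and the six-membered lactone (C4–O–C11–C9–C10–C5) closes in the same event as a 1,3-diaxial bridge across ring A, which leaves C5=C6 as the bridgehead alkene of a bicyclo[3.3.1]non-1-ene. C9 and C10 are controlled by the tether, which reaches C10 only on the α face that carries the C4 oxygen and must hold the carbonyl C11 endo over C5 (C10 methyl β, C11 α, C9 methyl β), and C8 is controlled by the (E) geometry of the tiglate, suprafacial addition keeping the C8 and C9 methyls cis. What the step needs is rate, not selectivity: the ester has to leave its favoured Z rotamer and the inside C10 methyl opposes the s-cis diene, and 1.5 GPa should pay for both because the compact transition state has a strongly negative activation volume and the more polar E rotamer is favoured by compression. [1,5]-Hydrogen shift of the diene, ester elimination and, at high dilution, intermolecular cycloaddition gain little from pressure and should stay slow at 60 °C.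

Step 6
Reactants: 8 bridged δ-lactone
Product: 9 4α-hydroxy-9α-(hydroxymethyl)-8β,9β,10β-trimethyl-Δ5(6)-octalin
Conditions: LiAlH4, THF, 0 °C → rt; aq. work-up
Reagents that add atoms: none
Why: Hydride reduction of the lactone gives the primary C11 alcohol and frees the C4 alcohol, and opening the bridge takes C5=C6 out of its strained bridgehead position without touching a stereocentre.

Step 7
Reactants: 9 4α-hydroxy-9α-(hydroxymethyl)-8β,9β,10β-trimethyl-Δ5(6)-octalin
Product: 10 4α-hydroxy-9α-(hydroxymethyl)-8β,9β,10β-trimethyl-5α-decalin (trans-fused)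
Conditions: [Ir(cod)(PCy3)(py)]PF6 (5–10 mol%), H2 (1 atm), CH2Cl2, rt
Reagents that add atoms: none
Why: Hydroxyl-directed hydrogenation with Crabtree's catalyst: the cationic iridium binds the α-face hydroxyls (the axial C9–CH2OH lies 1,3 to C5, the C4–OH is allylic) and should deliver H2 to C5=C6 from the α face, away from the C10 and C8 methyls, setting C5–H α (trans fusion).

Step 8
Reactants: 10 4α-hydroxy-9α-(hydroxymethyl)-8β,9β,10β-trimethyl-5α-decalin
Product: 11 9α-(hydroxymethyl)-8β,9β,10β-trimethyl-5α-decalin-4-one
Conditions: NaOCl (aq), AcOH, 0 °C → rt, short reaction time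
Reagents that add atoms: none
Why: Hypochlorite in acetic acid oxidises secondary carbinols much faster than primary ones and the neopentyl C11 alcohol is shielded further, while the trans-decalin geometry keeps that hydroxyl from closing a hemiketal onto C4 and the brief, weakly acidic conditions should not enolise toward C5.

Step 9
Reactants: 11 9α-(hydroxymethyl)-8β,9β,10β-trimethyl-5α-decalin-4-one
Product: 12 [(1R,2S,4aS,8aS)-1,2,8a-trimethyl-5-methylidenedecahydronaphthalen-1-yl]methanol
Conditions: Zn, CH2Br2, TiCl4 (preformed reagent, excess), THF/CH2Cl2, 0 °C → rt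
Reagents that add atoms: dibromomethane, BrCBr
Why: Takai–Lombardo methylenation uses a non-basic Zn/Ti gem-dimetallic reagent that olefinates hindered, enolisable ketones without epimerising the α-centre C5 and tolerates the free alcohol when used in excess.

Step 10
Reactants: 12 [(1R,2S,4aS,8aS)-1,2,8a-trimethyl-5-methylidenedecahydronaphthalen-1-yl]methanol
Product: 13 (1R,2S,4aS,8aS)-1,2,8a-trimethyl-5-methylidenedecahydronaphthalene-1-carbaldehyde
Conditions: Dess–Martin periodinane, CH2Cl2, rt
Reagents that add atoms: none
Why: Dess–Martin oxidation of the neopentyl primary alcohol gives an aldehyde with no α-hydrogen, and the 1,1-disubstituted alkene is inert to the reagent.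

Step 11
Reactants: 14 methyl 4-hydroxybenzoate
Product: 15 methyl 4-hydroxy-3-iodobenzoate
Conditions: ICl, AcOH, 65 °C
Reagents that add atoms: iodine monochloride, ClI
Why: Electrophilic aromatic iodination goes ortho to the hydroxyl because the para position is blocked and the ester directs meta to the same carbon.

Step 12
Reactants: 15 methyl 4-hydroxy-3-iodobenzoate
Product: 16 methyl 3-iodo-4-(methoxymethoxy)benzoate
Conditions: MOMCl, iPr2NEt, CH2Cl2, 0 °C → rt
Reagents that add atoms: chloromethyl methyl ether, COCCl
Why: O-Alkylation of the phenol gives a MOM acetal that is inert to the organomagnesium, xanthate and tin hydride steps and can chelate magnesium.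

Step 13
Reactants: 13 (1R,2S,4aS,8aS)-1,2,8a-trimethyl-5-methylidenedecahydronaphthalene-1-carbaldehyde; 16 methyl 3-iodo-4-(methoxymethoxy)benzoate
Product: 18 methyl 3-{hydroxy[(1R,2S,4aS,8aS)-1,2,8a-trimethyl-5-methylidenedecahydronaphthalen-1-yl]methyl}-4-(methoxymethoxy)benzoate (C11 epimer mixture), via arylmagnesium chloride 17 (not isolated)
Conditions: 16 (3 equiv), iPrMgCl·LiCl (2.9 equiv), THF, −40 °C; then 13, −40 → 0 °C; aq. NH4Cl
Reagents that add atoms: none
Why: Iodine–magnesium exchange with the LiCl-activated isopropyl Grignard at −40 °C is faster than attack on the methyl ester, and the arylmagnesium then adds 1,2 to the non-enolisable aldehyde, forming the C11 carbinol centre without control before its removal in step 15.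

Step 14
Reactants: 18 methyl 3-{hydroxy[(1R,2S,4aS,8aS)-1,2,8a-trimethyl-5-methylidenedecahydronaphthalen-1-yl]methyl}-4-(methoxymethoxy)benzoate
Product: 19 S-methyl xanthate of 18 (O-[aryl(decalinyl)methyl] S-methyl dithiocarbonate)
Conditions: NaH, imidazole (cat.), THF, 0 °C; CS2; then MeI, rt
Reagents that add atoms: carbon disulfide, S=C=S; iodomethane, CI
Why: Xanthate formation from the sodium alkoxide (first stage of the Barton–McCombie deoxygenation) uses a small electrophile that the hindered alkoxide can reach, and the lack of a β-hydrogen on C9 excludes Chugaev elimination.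

Step 15
Reactants: 19 S-methyl xanthate of 18
Product: 20 methyl 4-(methoxymethoxy)-3-{[(1R,2S,4aS,8aS)-1,2,8a-trimethyl-5-methylidenedecahydronaphthalen-1-yl]methyl}benzoate
Conditions: Bu3SnH, AIBN (cat.), toluene, 100 °C
Reagents that add atoms: none
Why: Barton–McCombie deoxygenation proceeds by stannyl radical addition to C=S, β-scission to the benzylic C11 radical and hydrogen transfer from the tin hydride, a radical path that avoids the Wagner–Meerwein shift a neopentyl benzylic cation would risk.

Step 16
Reactants: 20 methyl 4-(methoxymethoxy)-3-{[(1R,2S,4aS,8aS)-1,2,8a-trimethyl-5-methylidenedecahydronaphthalen-1-yl]methyl}benzoate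
Product: 21 methyl 4-hydroxy-3-{[(1R,2S,4aS,8aS)-1,2,8a-trimethyl-5-methylidenedecahydronaphthalen-1-yl]methyl}benzoate (CNP0169318.1)
Conditions: ZnBr2, n-PrSH, CH2Cl2, 0 °C
Reagents that add atoms: none
Why: Lewis acid/thiol cleavage of the phenolic MOM acetal (ZnBr2 activates the acetal, the thiol takes the methoxymethyl group) is aprotic and should spare the exocyclic alkene and the methyl ester.

Compound list
1 | 3-methylcyclohex-2-en-1-one | CC1=CC(=O)CCC1 | starting material
2 | 2-iodo-3-methylcyclohex-2-en-1-one | CC1=C(I)C(=O)CCC1 | intermediate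
3 | (R)-2-iodo-3-methylcyclohex-2-en-1-ol | O[C@@H]1CCCC(C)=C1I | intermediate
4 | vinylboronic acid pinacol ester | C=CB1OC(C)(C)C(C)(C)O1 | starting material
5 | (R)-3-methyl-2-vinylcyclohex-2-en-1-ol | O[C@@H]1CCCC(C)=C1C=C | intermediate
6 | tiglic acid | C/C=C(\C)C(=O)O | starting material
7 | (1R)-3-methyl-2-vinylcyclohex-2-en-1-yl (2E)-2-methylbut-2-enoate | C/C=C(\C)C(=O)O[C@@H]1CCCC(C)=C1C=C | intermediate
8 | bridged δ-lactone (11→4α lactone, 8β,9β,10β-trimethyl, bridgehead C5=C6) | O=C1O[C@@H]2CCC[C@@]3(C)C2=CC[C@H](C)[C@@]13C | intermediate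
9 | 4α-hydroxy-9α-(hydroxymethyl)-8β,9β,10β-trimethyl-Δ5(6)-octalin | O[C@@H]1CCC[C@@]2(C)C1=CC[C@H](C)[C@@]2(C)CO | intermediate
10 | 4α-hydroxy-9α-(hydroxymethyl)-8β,9β,10β-trimethyl-5α-decalin | O[C@@H]1CCC[C@@]2(C)[C@H]1CC[C@H](C)[C@@]2(C)CO | intermediate
11 | 9α-(hydroxymethyl)-8β,9β,10β-trimethyl-5α-decalin-4-one | O=C1CCC[C@@]2(C)[C@H]1CC[C@H](C)[C@@]2(C)CO | intermediate
12 | [(1R,2S,4aS,8aS)-1,2,8a-trimethyl-5-methylidenedecahydronaphthalen-1-yl]methanol | C=C1CCC[C@@]2(C)[C@H]1CC[C@H](C)[C@@]2(C)CO | intermediate
13 | (1R,2S,4aS,8aS)-1,2,8a-trimethyl-5-methylidenedecahydronaphthalene-1-carbaldehyde | C=C1CCC[C@@]2(C)[C@H]1CC[C@H](C)[C@@]2(C)C=O | intermediate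
14 | methyl 4-hydroxybenzoate | COC(=O)c1ccc(O)cc1 | starting material
15 | methyl 4-hydroxy-3-iodobenzoate | COC(=O)c1ccc(O)c(I)c1 | intermediate
16 | methyl 3-iodo-4-(methoxymethoxy)benzoate | COCOc1ccc(C(=O)OC)cc1I | intermediate
17 | [5-(methoxycarbonyl)-2-(methoxymethoxy)phenyl]magnesium chloride (LiCl complex, not isolated) | COCOc1ccc(C(=O)OC)cc1[Mg]Cl | intermediate
18 | methyl 3-{hydroxy[(1R,2S,4aS,8aS)-1,2,8a-trimethyl-5-methylidenedecahydronaphthalen-1-yl]methyl}-4-(methoxymethoxy)benzoate (C11 epimers) | C=C1CCC[C@@]2(C)[C@H]1CC[C@H](C)[C@@]2(C)C(O)c1cc(C(=O)OC)ccc1OCOC | intermediate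
19 | S-methyl xanthate of 18 | C=C1CCC[C@@]2(C)[C@H]1CC[C@H](C)[C@@]2(C)C(OC(=S)SC)c1cc(C(=O)OC)ccc1OCOC | intermediate
20 | methyl 4-(methoxymethoxy)-3-{[(1R,2S,4aS,8aS)-1,2,8a-trimethyl-5-methylidenedecahydronaphthalen-1-yl]methyl}benzoate | C=C1CCC[C@@]2(C)[C@H]1CC[C@H](C)[C@@]2(C)Cc1cc(C(=O)OC)ccc1OCOC | intermediate
21 | methyl 4-hydroxy-3-{[(1R,2S,4aS,8aS)-1,2,8a-trimethyl-5-methylidenedecahydronaphthalen-1-yl]methyl}benzoate | C=C1CCC[C@@]2(C)[C@H]1CC[C@H](C)[C@@]2(C)Cc1cc(C(=O)OC)ccc1O | target

Total step count: 16. Longest linear sequence: 14 steps (steps 1–10 and 13–16, from compound 1); the aryl partner takes 2 steps (11–12).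

Steps most likely to fail

1. Step 5 (key cycloaddition). The cyclisation may simply not start: the ester stays in its Z rotamer, the hindered s-cis diene is not reached, and slow intermolecular cycloaddition or diene isomerisation takes over. The fallback sets out from dienol 5 and returns at diol 9. Dienol 5 is converted to its bromomagnesium alkoxide (MeMgBr, toluene, 0 °C) and stirred with methyl tiglate (rt → 60 °C). The magnesium on the C4 oxygen also binds the ester carbonyl, so the reaction runs as a Lewis-acid-tethered, hydroxyl-directed intermolecular Diels–Alder, a known reaction type for 2-vinylcyclohex-2-enols with acrylates. The link C4–O–Mg···O=C11 is five atoms long, no bridgehead alkene is formed and no ester rotamer has to be populated. Delivery is again on the α face with C11 endo, which should give methyl 4α-hydroxy-8β,9β,10β-trimethyl-Δ5(6)-octalin-9α-carboxylate F1. LiAlH4 (THF, 0 °C) then reduces this ester to diol 9.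

2. Step 13 (aryl addition). The ester-bearing arylmagnesium may self-condense or be quenched before it adds to the doubly neopentyl aldehyde, since it cannot be warmed. The fallback sets out from aldehyde 13 and returns at carbinol 18. Commercial 4-bromo-2-iodophenol is protected (MOMCl, iPr2NEt, CH2Cl2) as 4-bromo-2-iodo-1-(methoxymethoxy)benzene F2. Selective iodine–magnesium exchange (iPrMgCl·LiCl, THF, −20 °C) gives the ester-free [5-bromo-2-(methoxymethoxy)phenyl]magnesium chloride F3, which is stable at room temperature and can be forced onto 13 (rt → 40 °C, LaCl3·2LiCl if needed). This gives [5-bromo-2-(methoxymethoxy)phenyl][(1R,2S,4aS,8aS)-1,2,8a-trimethyl-5-methylidenedecahydronaphthalen-1-yl]methanol F4. Palladium-catalysed methoxycarbonylation of the aryl bromide (Pd(OAc)2, Xantphos, CO 1 atm, MeOH, Et3N, 70 °C) then installs the ester and gives 18.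

3. Step 7 (C5 hydrogenation). Facial selectivity may be poor, or the hydrogenation may stall because the 4,11-diol chelates and deactivates the cationic iridium. The fallback sets out from diol 9 and returns at diol 10. A metal-hydride hydrogen-atom-transfer hydrogenation (Mn(dpm)3 cat., PhSiH3, t-BuOOH, i-PrOH, rt) places a hydrogen atom on C6. The tertiary C5 radical is then quenched axially from the α face, anti to the C10 methyl, which should give the trans-fused 10 without relying on coordination. This path makes no new compound (F0).

Further compounds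
F1 | step 5 | methyl 4α-hydroxy-8β,9β,10β-trimethyl-Δ5(6)-octalin-9α-carboxylate | O[C@@H]1CCC[C@@]2(C)C1=CC[C@H](C)[C@@]2(C)C(=O)OC
F2 | step 13 | 4-bromo-2-iodo-1-(methoxymethoxy)benzene | COCOc1ccc(Br)cc1I
F3 | step 13 | [5-bromo-2-(methoxymethoxy)phenyl]magnesium chloride | COCOc1ccc(Br)cc1[Mg]Cl
F4 | step 13 | [5-bromo-2-(methoxymethoxy)phenyl][(1R,2S,4aS,8aS)-1,2,8a-trimethyl-5-methylidenedecahydronaphthalen-1-yl]methanol | C=C1CCC[C@@]2(C)[C@H]1CC[C@H](C)[C@@]2(C)C(O)c1cc(Br)ccc1OCOC
F0 | step 7 | none | none
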